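Ring C of the lower unit, with C4 carried as a ketone, is a benzo-fused dihydropyranone and is cut at O1–C8a and C2–C3. One flask joins 3,4-bis(benzyloxy)benzaldehyde to the silyl enol ether of a 2-fluoroaryl benzyloxymethyl ketone: a catalyst-controlled Mukaiyama aldol makes C2–C3, and the released C2 alkoxide then displaces the fluorine on A-ring C8a, which the C4 carbonyl on neighbouring C4a activates (a benzo-Danishefsky diene with fluoride as leaving group). The precursor already carries the upper fisetinidol unit, made by asymmetric rhodium-catalysed arylation of a chalcone and hydroboration of the derived 4H-chromene. Debenzylation and equatorial hydride delivery to C4 finish the 3,4-cis diol.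

Key step: step 11

Remark: compounds 1, 7, 9, 16 and 20 are taken as catalogue chemicals; the sense of induction of the chiral catalysts in steps 6 and 11 is assigned by analogy, and the mirror-image catalyst is used if the sense proves opposite.

Flavan numbering (O1, C2, C3, C4, C4a, C5–C8, C8a) is used for both units; "upper" is the fisetinidol unit and "lower" is the unit whose ring C is closed in step 11.

Step 1
Reactants: 1 4-bromo-3-fluorophenol
Product: 2 4-bromo-5-fluoro-2-iodophenol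
Conditions: NIS, TsOH·H2O (cat.), MeCN, 0 °C to rt
Reagents that add atoms: N-iodosuccinimide O=C1CCC(=O)N1I
Why: Electrophilic aromatic iodination, in which the hydroxyl directs ortho and, with the para position blocked by bromine, iodine should enter the less hindered ortho carbon that is also para to fluorine.

Step 2
Reactants: 2 4-bromo-5-fluoro-2-iodophenol
Product: 3 1-(benzyloxy)-4-bromo-5-fluoro-2-iodobenzene
Conditions: BnBr, K2CO3, DMF, rt
Reagents that add atoms: benzyl bromide BrCc1ccccc1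
Why: Williamson ether synthesis on the phenoxide, which is the only nucleophilic site.

Step 3
Reactants: 3 1-(benzyloxy)-4-bromo-5-fluoro-2-iodobenzene
Product: 6 [2-(benzyloxy)-5-bromo-4-fluorophenyl]boronic acid, via arylmagnesium chloride 4 (not isolated), via diisopropyl arylboronate 5 (not isolated)
Conditions: i-PrMgCl·LiCl, THF, −20 °C; B(Oi-Pr)3, −20 °C to rt; aq. HCl
Reagents that add atoms: triisopropyl borate CC(C)OB(OC(C)C)OC(C)C; water O
Why: Halogen–magnesium exchange followed by borylation, selective because iodine exchanges far faster than bromine, so the Grignard reagent forms only at the carbon ortho to the benzyloxy group.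

Step 4
Reactants: 7 4-(benzyloxy)-2-hydroxybenzaldehyde
Product: 8 4-(benzyloxy)-2-(methoxymethoxy)benzaldehyde
Conditions: MOMCl, i-Pr2NEt, CH2Cl2, 0 °C to rt
Reagents that add atoms: chloromethyl methyl ether COCCl
Why: O-Alkylation (MOM protection) masks the phenol that later becomes the upper ring oxygen, so the derived enone stays electrophilic under basic conditions.

Step 5
Reactants: 8 4-(benzyloxy)-2-(methoxymethoxy)benzaldehyde; 9 1-[3,4-bis(benzyloxy)phenyl]ethan-1-one
Product: 10 (E)-3-[4-(benzyloxy)-2-(methoxymethoxy)phenyl]-1-[3,4-bis(benzyloxy)phenyl]prop-2-en-1-one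
Conditions: KOH (aq.), EtOH/THF, rt
Reagents that add atoms: none
Why: Claisen–Schmidt condensation of a non-enolisable aldehyde with the methyl ketone should give the (E)-enone.

Step 6
Reactants: 10 (E)-3-[4-(benzyloxy)-2-(methoxymethoxy)phenyl]-1-[3,4-bis(benzyloxy)phenyl]prop-2-en-1-one; 6 [2-(benzyloxy)-5-bromo-4-fluorophenyl]boronic acid
Product: 11 (3S)-3-[2-(benzyloxy)-5-bromo-4-fluorophenyl]-3-[4-(benzyloxy)-2-(methoxymethoxy)phenyl]-1-[3,4-bis(benzyloxy)phenyl]propan-1-one
Conditions: [RhCl(C2H4)2]2 (2.5 mol%), (S,S)-2,5-diphenylbicyclo[2.2.2]octa-2,5-diene (5.5 mol%), KOH (0.5 equiv), dioxane/H2O, 40 °C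
Reagents that add atoms: none
Why: Hayashi–Miyaura asymmetric 1,4-addition, in which the aryl–rhodium species bearing the chiral diene inserts one enone face and sets the diarylmethine centre (future upper C4) as S under ligand control, the aryl bromide being inert to monovalent rhodium.

Step 7
Reactants: 11 (3S)-3-[2-(benzyloxy)-5-bromo-4-fluorophenyl]-3-[4-(benzyloxy)-2-(methoxymethoxy)phenyl]-1-[3,4-bis(benzyloxy)phenyl]propan-1-one
Product: 13 (4S)-7-(benzyloxy)-4-[2-(benzyloxy)-5-bromo-4-fluorophenyl]-2-[3,4-bis(benzyloxy)phenyl]-4H-chromene, via phenol ketone 12 (not isolated)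
Conditions: TsOH·H2O (cat.), MeOH/toluene, 60 °C; then toluene, 4 Å MS, 90 °C, Ar
Reagents that add atoms: none
Why: Acid-catalysed acetal cleavage frees the phenol, which adds to the ketone and dehydrates to the cyclic enol ether (cyclodehydration to a 4H-chromene) without touching the C4 centre.

Step 8
Reactants: 13 (4S)-7-(benzyloxy)-4-[2-(benzyloxy)-5-bromo-4-fluorophenyl]-2-[3,4-bis(benzyloxy)phenyl]-4H-chromene
Product: 15 (2R,3S,4S)-7-(benzyloxy)-4-[2-(benzyloxy)-5-bromo-4-fluorophenyl]-2-[3,4-bis(benzyloxy)phenyl]chroman-3-ol (2,3-trans-3,4-trans), via C3 alkylborane 14 (not isolated)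
Conditions: BH3·THF, THF, 0 °C to rt; then NaOH (aq.), H2O2, 0 °C
Reagents that add atoms: hydrogen peroxide OO
Why: Hydroboration–oxidation, in which borane adds syn with boron at C3 (β to the ring oxygen) from the face opposite the C4 aryl group and is oxidised with retention, so C4 sets C3 (S) and C2 (R).

Step 9
Reactants: 15 (2R,3S,4S)-7-(benzyloxy)-4-[2-(benzyloxy)-5-bromo-4-fluorophenyl]-2-[3,4-bis(benzyloxy)phenyl]chroman-3-ol; 16 2-(benzyloxy)-N-methoxy-N-methylacetamide
Product: 18 2-(benzyloxy)-1-{4-(benzyloxy)-5-[(2R,3S,4S)-7-(benzyloxy)-2-[3,4-bis(benzyloxy)phenyl]-3-hydroxychroman-4-yl]-2-fluorophenyl}ethan-1-one, via aryllithium lithium alkoxide 17 (not isolated)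
Conditions: n-BuLi (2.2 equiv), THF, −78 °C; then 16, −78 to −20 °C; aq. NH4Cl
Reagents that add atoms: none
Why: Bromine–lithium exchange at −78 °C (after deprotonation of the C3 hydroxyl) should outrun loss of LiF, and the aryllithium is acylated once through the chelated tetrahedral intermediate of the Weinreb ketone synthesis.

Step 10
Reactants: 18 2-(benzyloxy)-1-{4-(benzyloxy)-5-[(2R,3S,4S)-7-(benzyloxy)-2-[3,4-bis(benzyloxy)phenyl]-3-hydroxychroman-4-yl]-2-fluorophenyl}ethan-1-one
Product: 19 (Z)-trimethylsilyl enol ether of 18 in which the chroman 3-hydroxyl is also a trimethylsilyl ether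
Conditions: TMSOTf (2.5 equiv), Et3N, CH2Cl2, 0 °C
Reagents that add atoms: trimethylsilyl triflate C[Si](C)(C)OS(=O)(=O)C(F)(F)F
Why: Soft enolisation with O-silylation should give the (Z)-enol silane (silyloxy and benzyloxy cis) and silylates the free hydroxyl in the same operation.

Step 11
Reactants: 19 (Z)-trimethylsilyl enol ether of 18 (3-O-trimethylsilyl); 20 3,4-bis(benzyloxy)benzaldehyde
Product: 23 (2R,3R)-3,7-bis(benzyloxy)-6-[(2R,3S,4S)-7-(benzyloxy)-2-[3,4-bis(benzyloxy)phenyl]-3-hydroxychroman-4-yl]-2-[3,4-bis(benzyloxy)phenyl]chroman-4-one, via trichlorosilyl aldolate 21 (not isolated), via anti aldol 22 (not isolated)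
Conditions: (S,S)-1,1'-binaphthyl-2,2'-diamine-derived bisphosphoramide (pentane-1,5-diyl-bridged, 5 mol%), SiCl4 (1.5 equiv), i-Pr2NEt (10 mol%), CH2Cl2, −78 °C; then CsF (excess), DMF, −78 °C to rt, same flask
Reagents that add atoms: none
Why: The bisphosphoramide-bound trichlorosilyl cation activates aldehyde 20 and the (Z)-enol silane of 19 adds through an open transition state to its Si face, forming C2–C3 and fixing C2 as R under catalyst control, the aldolate being held as the silicon chelate 21 so that it cannot revert. Fluoride then cleaves the O–Si bonds and the C2 alkoxide of 22 attacks C8a, the fluorine-bearing carbon next to C4a and its C4 ketone, by addition–elimination (SNAr) through a Meisenheimer enolate, forming O1–C8a. Ring C closes in the 6-endo-trig mode, the arene bond C8a=C4a conjugated to C4=O acting as a β-fluoro enone, so the sequence is the stepwise benzo-analogue of a Danishefsky-diene hetero-Diels–Alder reaction with fluoride in the role of the methoxy leaving group. C3 ends trans to the C2 aryl group (both equatorial, 3R) either directly from the anti aldol or by fluoride-mediated epimerisation α to the new ketone, so the aldol diastereoselectivity is not critical. The step needs absolute control at C2 (catalyst), six- over five-membered closure (the C3 oxygen is capped as a benzyl ether, so only the C2 oxygen can arylate) and site selectivity (C8a bears the only fluorine and is the only carbon activated by the ketone). The closest known reactions are Lewis-base-catalysed SiCl4 Mukaiyama aldol additions of enol silanes to aromatic aldehydes and alkoxide SNAr cyclisations of 2-fluoroaryl ketones to chroman-4-ones.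

Step 12
Reactants: 23 (2R,3R)-3,7-bis(benzyloxy)-6-[(2R,3S,4S)-7-(benzyloxy)-2-[3,4-bis(benzyloxy)phenyl]-3-hydroxychroman-4-yl]-2-[3,4-bis(benzyloxy)phenyl]chroman-4-one
Product: 24 (2R,3R)-2-(3,4-dihydroxyphenyl)-6-[(2R,3S,4R)-2-(3,4-dihydroxyphenyl)-3,7-dihydroxychroman-4-yl]-3,7-dihydroxychroman-4-one
Conditions: H2 (1 atm), Pd(OH)2/C, EtOAc/MeOH, rt
Reagents that add atoms: none
Why: Catalytic hydrogenolysis should cleave all seven benzyl ethers while the chromanone carbonyl (deactivated by the para oxygen) survives; it is placed before the C4 alcohol exists because a 7-hydroxyflavan-4-ol would itself be hydrogenolysed.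

Step 13
Reactants: 24 (2R,3R)-2-(3,4-dihydroxyphenyl)-6-[(2R,3S,4R)-2-(3,4-dihydroxyphenyl)-3,7-dihydroxychroman-4-yl]-3,7-dihydroxychroman-4-one
Product: 27 (2R,3S,4S)-2-(3,4-dihydroxyphenyl)-6-[(2R,3S,4R)-2-(3,4-dihydroxyphenyl)-3,7-dihydroxychroman-4-yl]chromane-3,4,7-triol (CNP0280090.4), via octakis(trimethylsilyl) ether 25 (not isolated), via silylated lithium C4 alkoxide 26 (not isolated)
Conditions: BSA, THF, 40 °C, then evaporate; LiBH(s-Bu)3 (L-Selectride), THF, −78 °C; then Bu4NF, AcOH, THF/MeOH, 0 °C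
Reagents that add atoms: none
Why: Transient per-O-silylation prevents the phenoxide formation that would deactivate the ketone, and the bulky borohydride should attack the half-chair chromanone from the equatorial direction (substrate-controlled hydride reduction), giving the axial C4 alcohol cis to the equatorial C3 oxygen (4S) before buffered fluoride removes the silyl groups.

Compound list
1 | 4-bromo-3-fluorophenol | Oc1ccc(Br)c(F)c1 | starting material
2 | 4-bromo-5-fluoro-2-iodophenol | Oc1cc(F)c(Br)cc1I | intermediate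
3 | 1-(benzyloxy)-4-bromo-5-fluoro-2-iodobenzene | Ic1cc(Br)c(F)cc1OCc1ccccc1 | intermediate
4 | [2-(benzyloxy)-5-bromo-4-fluorophenyl]magnesium chloride (not isolated) | Cl[Mg]c1cc(Br)c(F)cc1OCc1ccccc1 | intermediate
5 | diisopropyl [2-(benzyloxy)-5-bromo-4-fluorophenyl]boronate (not isolated) | CC(C)OB(OC(C)C)c1cc(Br)c(F)cc1OCc1ccccc1 | intermediate
6 | [2-(benzyloxy)-5-bromo-4-fluorophenyl]boronic acid | OB(O)c1cc(Br)c(F)cc1OCc1ccccc1 | intermediate
7 | 4-(benzyloxy)-2-hydroxybenzaldehyde | O=Cc1ccc(OCc2ccccc2)cc1O | starting material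
8 | 4-(benzyloxy)-2-(methoxymethoxy)benzaldehyde | O=Cc1ccc(OCc2ccccc2)cc1OCOC | intermediate
9 | 1-[3,4-bis(benzyloxy)phenyl]ethan-1-one | CC(=O)c1ccc(OCc2ccccc2)c(OCc2ccccc2)c1 | starting material
10 | (E)-3-[4-(benzyloxy)-2-(methoxymethoxy)phenyl]-1-[3,4-bis(benzyloxy)phenyl]prop-2-en-1-one | O=C(/C=C/c1ccc(OCc2ccccc2)cc1OCOC)c1ccc(OCc2ccccc2)c(OCc2ccccc2)c1 | intermediate
11 | (3S)-3-[2-(benzyloxy)-5-bromo-4-fluorophenyl]-3-[4-(benzyloxy)-2-(methoxymethoxy)phenyl]-1-[3,4-bis(benzyloxy)phenyl]propan-1-one | O=C(C[C@@H](c1ccc(OCc2ccccc2)cc1OCOC)c1cc(Br)c(F)cc1OCc1ccccc1)c1ccc(OCc2ccccc2)c(OCc2ccccc2)c1 | intermediate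
12 | (3S)-3-[2-(benzyloxy)-5-bromo-4-fluorophenyl]-3-[4-(benzyloxy)-2-hydroxyphenyl]-1-[3,4-bis(benzyloxy)phenyl]propan-1-one (not isolated) | O=C(C[C@@H](c1ccc(OCc2ccccc2)cc1O)c1cc(Br)c(F)cc1OCc1ccccc1)c1ccc(OCc2ccccc2)c(OCc2ccccc2)c1 | intermediate
13 | (4S)-7-(benzyloxy)-4-[2-(benzyloxy)-5-bromo-4-fluorophenyl]-2-[3,4-bis(benzyloxy)phenyl]-4H-chromene | c1ccccc1COc1ccc2c(c1)OC(c1ccc(OCc3ccccc3)c(OCc3ccccc3)c1)=C[C@@H]2c1cc(Br)c(F)cc1OCc1ccccc1 | intermediate
14 | C3 alkylborane from syn hydroboration of 13, boron trans to the C4 aryl group (not isolated) | c1ccccc1COc1ccc2c(c1)O[C@H](c1ccc(OCc3ccccc3)c(OCc3ccccc3)c1)[C@@H](B)[C@@H]2c1cc(Br)c(F)cc1OCc1ccccc1 | intermediate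
15 | (2R,3S,4S)-7-(benzyloxy)-4-[2-(benzyloxy)-5-bromo-4-fluorophenyl]-2-[3,4-bis(benzyloxy)phenyl]chroman-3-ol | c1ccccc1COc1ccc2c(c1)O[C@H](c1ccc(OCc3ccccc3)c(OCc3ccccc3)c1)[C@@H](O)[C@@H]2c1cc(Br)c(F)cc1OCc1ccccc1 | intermediate
16 | 2-(benzyloxy)-N-methoxy-N-methylacetamide | CON(C)C(=O)COCc1ccccc1 | starting material
17 | aryllithium lithium alkoxide from 15, lithium in place of bromine and on the C3 oxygen (not isolated) | c1ccccc1COc1ccc2c(c1)O[C@H](c1ccc(OCc3ccccc3)c(OCc3ccccc3)c1)[C@@H](O[Li])[C@@H]2c1cc([Li])c(F)cc1OCc1ccccc1 | intermediate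
18 | 2-(benzyloxy)-1-{4-(benzyloxy)-5-[(2R,3S,4S)-7-(benzyloxy)-2-[3,4-bis(benzyloxy)phenyl]-3-hydroxychroman-4-yl]-2-fluorophenyl}ethan-1-one | c1ccccc1COc1ccc2c(c1)O[C@H](c1ccc(OCc3ccccc3)c(OCc3ccccc3)c1)[C@@H](O)[C@@H]2c1cc(C(=O)COCc2ccccc2)c(F)cc1OCc1ccccc1 | intermediate
19 | (Z)-trimethylsilyl enol ether of 18, chroman 3-hydroxyl as trimethylsilyl ether | c1ccccc1COc1ccc2c(c1)O[C@H](c1ccc(OCc3ccccc3)c(OCc3ccccc3)c1)[C@@H](O[Si](C)(C)C)[C@@H]2c1cc(/C(O[Si](C)(C)C)=C/OCc2ccccc2)c(F)cc1OCc1ccccc1 | intermediate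
20 | 3,4-bis(benzyloxy)benzaldehyde | O=Cc1ccc(OCc2ccccc2)c(OCc2ccccc2)c1 | starting material
21 | trichlorosilyl ether of the (2R,3R)-anti aldol, 2-(benzyloxy)-3-[3,4-bis(benzyloxy)phenyl]-3-(trichlorosilyloxy)propan-1-one on the 2-fluoroaryl ring, chroman 3-O-trimethylsilyl (not isolated) | c1ccccc1COc1ccc2c(c1)O[C@H](c1ccc(OCc3ccccc3)c(OCc3ccccc3)c1)[C@@H](O[Si](C)(C)C)[C@@H]2c1cc(C(=O)[C@H](OCc2ccccc2)[C@H](O[Si](Cl)(Cl)Cl)c2ccc(OCc3ccccc3)c(OCc3ccccc3)c2)c(F)cc1OCc1ccccc1 | intermediate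
22 | (2R,3R)-anti aldol released by fluoride, shown as the neutral β-hydroxy ketone (reacts as its alkoxide, not isolated) | c1ccccc1COc1ccc2c(c1)O[C@H](c1ccc(OCc3ccccc3)c(OCc3ccccc3)c1)[C@@H](O)[C@@H]2c1cc(C(=O)[C@H](OCc2ccccc2)[C@H](O)c2ccc(OCc3ccccc3)c(OCc3ccccc3)c2)c(F)cc1OCc1ccccc1 | intermediate
23 | (2R,3R)-3,7-bis(benzyloxy)-6-[(2R,3S,4S)-7-(benzyloxy)-2-[3,4-bis(benzyloxy)phenyl]-3-hydroxychroman-4-yl]-2-[3,4-bis(benzyloxy)phenyl]chroman-4-one | c1ccccc1COc1ccc2c(c1)O[C@H](c1ccc(OCc3ccccc3)c(OCc3ccccc3)c1)[C@@H](O)[C@@H]2c1cc2c(cc1OCc1ccccc1)O[C@H](c1ccc(OCc3ccccc3)c(OCc3ccccc3)c1)[C@@H](OCc1ccccc1)C2=O | intermediate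
24 | (2R,3R)-2-(3,4-dihydroxyphenyl)-6-[(2R,3S,4R)-2-(3,4-dihydroxyphenyl)-3,7-dihydroxychroman-4-yl]-3,7-dihydroxychroman-4-one | Oc1ccc2c(c1)O[C@H](c1ccc(O)c(O)c1)[C@@H](O)[C@@H]2c1cc2c(cc1O)O[C@H](c1ccc(O)c(O)c1)[C@@H](O)C2=O | intermediate
25 | octakis(trimethylsilyl) ether of 24 (not isolated) | C[Si](C)(C)Oc1ccc2c(c1)O[C@H](c1ccc(O[Si](C)(C)C)c(O[Si](C)(C)C)c1)[C@@H](O[Si](C)(C)C)[C@@H]2c1cc2c(cc1O[Si](C)(C)C)O[C@H](c1ccc(O[Si](C)(C)C)c(O[Si](C)(C)C)c1)[C@@H](O[Si](C)(C)C)C2=O | intermediate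
26 | lithium C4 alkoxide of the octakis(trimethylsilyl) 3,4-cis alcohol (not isolated) | C[Si](C)(C)Oc1ccc2c(c1)O[C@H](c1ccc(O[Si](C)(C)C)c(O[Si](C)(C)C)c1)[C@@H](O[Si](C)(C)C)[C@@H]2c1cc2c(cc1O[Si](C)(C)C)O[C@H](c1ccc(O[Si](C)(C)C)c(O[Si](C)(C)C)c1)[C@@H](O[Si](C)(C)C)[C@H]2O[Li] | intermediate
27 | (2R,3S,4S)-2-(3,4-dihydroxyphenyl)-6-[(2R,3S,4R)-2-(3,4-dihydroxyphenyl)-3,7-dihydroxychroman-4-yl]chromane-3,4,7-triol | Oc1ccc2c(c1)O[C@H](c1ccc(O)c(O)c1)[C@@H](O)[C@@H]2c1cc2c(cc1O)O[C@H](c1ccc(O)c(O)c1)[C@@H](O)[C@H]2O | target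

Total step count: 13. Longest linear sequence: 11 steps (1, 2, 3, 6, 7, 8, 9, 10, 11, 12, 13).

Steps most likely to fail

Step 11. The fluoride-released aldolate may undergo retro-aldol cleavage (or E1cB loss of water to the α-benzyloxychalcone) faster than it closes the ring, which would erode the catalyst-set C2 configuration. Fallback, setting out from 18 and returning at 23: stereocontrol is moved from the catalyst to a separation. Ketone 18 is converted with LiHMDS (2.2 equiv, THF, −78 °C) into its lithium alkoxide enolate, aldehyde 20 is added, and the lithium aldolate is driven to ring closure by warming with DMPU under equilibrating conditions. Both trans-dihydroflavonols should then form: 23 and its lower-unit (2S,3S) diastereomer F1. Because the enantiopure upper unit makes them diastereomers, 23 is obtained by chromatography.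

Step 6. Transmetalation and enone insertion may be slow with two ortho-oxygenated aryl partners, so that protodeboronation of 6 takes over. Fallback, setting out from 6 and returning at 12: the diarylmethine centre is set on a coumarin instead of a chalcone. Commercial 7-(benzyloxy)coumarin is arylated with 6 under Rh(acac)(C2H4)2/(R)-SEGPHOS in dioxane/H2O at 60 °C to give the 4-aryl-3,4-dihydrocoumarin F2. AlMe3 and N,O-dimethylhydroxylamine hydrochloride open the lactone to the phenolic Weinreb amide F3. The Grignard reagent 3,4-bis(benzyloxy)phenylmagnesium bromide F4, made from commercial 4-bromo-1,2-bis(benzyloxy)benzene and magnesium, then gives phenol ketone 12, which is dehydrated to 13 with the acid of step 7.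

Step 13. The hydride may strip transient silyl groups, leaving a phenoxide-deactivated ketone, and facial selectivity may be incomplete. Fallback, setting out from 24 and returning at 27: 24 is reduced with NaBH4 in EtOH/H2O at 0 °C, which by axial attack should give the 3,4-trans diol F5 (the C4 epimer of the target). F5 is then epimerised at C4 in dilute aqueous acetic acid through the benzylic cation stabilised by the 7-hydroxyl, and the 3,4-cis isomer 27 is separated on Sephadex LH-20 with recycling of F5.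

Further compounds
F1 | step 11 | lower-unit (2S,3S) diastereomer of 23 | c1ccccc1COc1ccc2c(c1)O[C@H](c1ccc(OCc3ccccc3)c(OCc3ccccc3)c1)[C@@H](O)[C@@H]2c1cc2c(cc1OCc1ccccc1)O[C@@H](c1ccc(OCc3ccccc3)c(OCc3ccccc3)c1)[C@H](OCc1ccccc1)C2=O
F2 | step 6 | (4S)-7-(benzyloxy)-4-[2-(benzyloxy)-5-bromo-4-fluorophenyl]chroman-2-one | O=C1C[C@H](c2cc(Br)c(F)cc2OCc2ccccc2)c2ccc(OCc3ccccc3)cc2O1
F3 | step 6 | (3S)-3-[2-(benzyloxy)-5-bromo-4-fluorophenyl]-3-[4-(benzyloxy)-2-hydroxyphenyl]-N-methoxy-N-methylpropanamide | CON(C)C(=O)C[C@@H](c1ccc(OCc2ccccc2)cc1O)c1cc(Br)c(F)cc1OCc1ccccc1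
F4 | step 6 | 3,4-bis(benzyloxy)phenylmagnesium bromide | Br[Mg]c1ccc(OCc2ccccc2)c(OCc2ccccc2)c1
F5 | step 13 | (2R,3S,4R)-2-(3,4-dihydroxyphenyl)-6-[(2R,3S,4R)-2-(3,4-dihydroxyphenyl)-3,7-dihydroxychroman-4-yl]chromane-3,4,7-triol | Oc1ccc2c(c1)O[C@H](c1ccc(O)c(O)c1)[C@@H](O)[C@@H]2c1cc2c(cc1O)O[C@H](c1ccc(O)c(O)c1)[C@@H](O)[C@@H]2O
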